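The cyclohexane is made from a cyclopentane. An (S)-4-silyloxycyclopentenone supplies the lactone-oxygen carbon (C6) and directs an isopropenyl cuprate to C5. The trapped silyl enol ether is cyclopropanated (a 1-silyloxybicyclo[3.1.0]hexane) and opened with FeCl3 (Saegusa–Ito ring expansion), which inserts the ring's only CH2 (C9) between the carbonyl carbon (C8) and the methyl-bearing carbon (C10). The step exploits that C10 is α to C8 in the five-membered ring but β in the six-membered ring, so the same ketone then accepts a vinyl cuprate that builds the C10 quaternary centre anti to C5. α′-Alkylation, trans-lactonization, α-methylenation, invertive Mitsunobu esterification at C8 and allylic oxidation complete the target.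

Key step: step 5

Remarks on the chemistry:
- Elemanolide numbering is used. The ring is C5–C10: C10 is the quaternary carbon (CH3 = C14, vinyl = C1=C2), C9 the ring CH2, C8 the carbinol carbon that carries the side-chain ester, C7 and C6 the lactone ring-fusion carbons (C6 bears O), and C5 carries C4(=C3)–C15. C11, C12 and C13 are the lactone α-carbon, carbonyl and exocyclic methylene. β is the face of the C10 methyl group, α the face of the C10 vinyl group.
- Assumption: 1 and 19 are bought as single enantiomers.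

Step 1
Reactants: 1 (S)-4-(tert-butyldimethylsilyloxy)cyclopent-2-en-1-one
Product: 2 (S)-4-(tert-butyldimethylsilyloxy)-2-iodocyclopent-2-en-1-one
Conditions: I2, pyridine, CH2Cl2, 0 °C → rt
Reagents that add atoms: iodine, II
Why: Pyridine-mediated addition–elimination (α-iodination of an enone) should place iodine on the α-carbon without touching the C6 stereocentre.

Step 2
Reactants: 2 (S)-4-(tert-butyldimethylsilyloxy)-2-iodocyclopent-2-en-1-one
Product: 3 (S)-4-(tert-butyldimethylsilyloxy)-2-methylcyclopent-2-en-1-one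
Conditions: MeZnCl, Pd(PPh3)4 (cat.), THF, 0 °C → rt
Reagents that add atoms: methylzinc chloride, C[Zn]Cl
Why: Negishi cross-coupling of the alkenyl iodide should replace iodine by the future C14 methyl under neutral conditions that do not provoke β-elimination of the silyloxy group.

Step 3
Reactants: 3 (S)-4-(tert-butyldimethylsilyloxy)-2-methylcyclopent-2-en-1-one
Product: 4 trans-4-(tert-butyldimethylsilyloxy)-2-methyl-3-(prop-1-en-2-yl)-1-(trimethylsilyloxy)cyclopent-1-ene (C5 β-isopropenyl, C6 α-OTBS)
Conditions: CH2=C(CH3)MgBr, CuBr·SMe2 (cat.), TMSCl, THF, −78 °C; Et3N, cold NaHCO3 work-up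
Reagents that add atoms: isopropenylmagnesium bromide, C=C(C)[Mg]Br; chlorotrimethylsilane, C[Si](C)(C)Cl
Why: TMSCl-accelerated copper-catalysed conjugate addition should deliver the isopropenyl group to C5 anti to the C6 silyloxy group (C5 set by substrate control) and trap the enolate regiospecifically as the C8=C10 silyl enol ether.

Step 4
Reactants: 4 trans-4-(tert-butyldimethylsilyloxy)-2-methyl-3-(prop-1-en-2-yl)-1-(trimethylsilyloxy)cyclopent-1-ene
Product: 5 3-(tert-butyldimethylsilyloxy)-5-methyl-4-(prop-1-en-2-yl)-1-(trimethylsilyloxy)bicyclo[3.1.0]hexane (cyclopropane CH2 anti to the isopropenyl group)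
Conditions: Et2Zn, CH2I2, CH2Cl2, 0 °C → rt
Reagents that add atoms: diiodomethane, ICI
Why: Simmons–Smith (Furukawa) cyclopropanation should take the electron-rich silyl enol ether in preference to the isopropenyl group, anti to the C5 substituent; the two new stereocentres are erased in step 5.

Step 5
Reactants: 5 3-(tert-butyldimethylsilyloxy)-5-methyl-4-(prop-1-en-2-yl)-1-(trimethylsilyloxy)bicyclo[3.1.0]hexane
Product: 7 (4,5-trans)-5-(tert-butyldimethylsilyloxy)-3-methyl-4-(prop-1-en-2-yl)cyclohex-2-en-1-one, via β-chloro ketone 6 (not isolated)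
Conditions: FeCl3, DMF, 0 °C → rt; then NaOAc, MeOH, 60 °C
Reagents that add atoms: none
Why: FeCl3 oxidises the electron-rich siloxycyclopropane by single-electron transfer, silicon is lost, and the cyclopropyloxy radical undergoes β-scission of the zero-bridge C8–C10 bond to the tertiary β-keto radical at C10, which abstracts chlorine to give 6; NaOAc then eliminates HCl towards C9 to give the conjugated enone. The closest known reaction is the Saegusa–Ito ring expansion of 1-silyloxybicyclo[n.1.0]alkanes to 2-cycloalkenones. No ring is closed: the six-membered ring arises from the five-membered ring of 5 by cleavage of the bond it shares with the cyclopropane, so the former cyclopropane CH2 becomes ring member C9 (expansion by one carbon). No new stereocentre is formed; the two cyclopropane stereocentres are erased and C5 and C6 are untouched. The step needs cleavage of the internal and not the external cyclopropane bond, which the C10 methyl group secures by making the internal-cleavage radical tertiary, and chemoselectivity over the isopropenyl group and the TBS ether, which rests on the much easier oxidation of the siloxycyclopropane and on DMF-moderated FeCl3.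

Step 6
Reactants: 7 (4,5-trans)-5-(tert-butyldimethylsilyloxy)-3-methyl-4-(prop-1-en-2-yl)cyclohex-2-en-1-one
Product: 8 methyl 2-[6-(tert-butyldimethylsilyloxy)-4-methyl-2-oxo-5-(prop-1-en-2-yl)cyclohex-3-en-1-yl]acetate (C7 β-CH2CO2Me, C6 α-OTBS, C5 β-isopropenyl)
Conditions: LDA, THF, −78 °C; BrCH2CO2Me, DMPU, −78 → −40 °C
Reagents that add atoms: methyl bromoacetate, COC(=O)CBr
Why: Kinetic deprotonation of the enone should occur at the α′-carbon C7 (cross-conjugated enolate), and enolate alkylation anti to the neighbouring C6 silyloxy group should set C7 trans to it.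

Step 7
Reactants: 8 methyl 2-[6-(tert-butyldimethylsilyloxy)-4-methyl-2-oxo-5-(prop-1-en-2-yl)cyclohex-3-en-1-yl]acetate
Product: 10 methyl 6α-(tert-butyldimethylsilyloxy)-8-oxo-13-norelema-1,3-dien-12-oate, via silyl enol ether 9 (not isolated)
Conditions: CH2=CHMgBr, CuBr·SMe2 (cat.), TMSCl, THF, −78 → −40 °C; 1 M HCl work-up
Reagents that add atoms: vinylmagnesium bromide, C=C[Mg]Br
Why: TMSCl-accelerated copper-catalysed conjugate addition to the β,β-disubstituted enone should bring the vinyl group onto C10 anti to the vicinal C5 isopropenyl group, creating the quaternary centre (vinyl α, methyl β), and the acidic work-up should cleave the silyl enol ether.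

Step 8
Reactants: 10 methyl 6α-(tert-butyldimethylsilyloxy)-8-oxo-13-norelema-1,3-dien-12-oate
Product: 12 8-oxo-13-norelema-1,3-dien-12,6α-olide (trans-fused keto lactone), via hydroxy ester 11 (not isolated)
Conditions: HF·pyridine, THF, 0 °C → rt; then CSA (cat.), CH2Cl2, rt
Reagents that add atoms: none
Why: Desilylation should free the 6α-hydroxyl, which is trans-diequatorial to the C7 acetate arm and should lactonize under mild acid catalysis (transesterification) to the trans-fused γ-lactone.

Step 9
Reactants: 12 8-oxo-13-norelema-1,3-dien-12,6α-olide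
Product: 13 8β-hydroxy-13-norelema-1,3-dien-12,6α-olide
Conditions: L-Selectride, THF, −78 °C; aq. NH4Cl
Reagents that add atoms: none
Why: The bulky hydride should attack C8 from the equatorial α-face, because the axial β-trajectory is blocked by the syn-axial C10 methyl group, giving the axial 8β-alcohol chemoselectively over the lactone (substrate-controlled ketone reduction).

Step 10
Reactants: 13 8β-hydroxy-13-norelema-1,3-dien-12,6α-olide
Product: 14 8β-(trimethylsilyloxy)-13-norelema-1,3-dien-12,6α-olide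
Conditions: N-(trimethylsilyl)imidazole, CH2Cl2, rt
Reagents that add atoms: N-(trimethylsilyl)imidazole, C[Si](C)(C)n1ccnc1
Why: O-Silylation should mask the 8β-hydroxyl, whose alkoxide could otherwise translactonize onto C12 during the enolate chemistry of step 11.

Step 11
Reactants: 14 8β-(trimethylsilyloxy)-13-norelema-1,3-dien-12,6α-olide
Product: 18 8β-hydroxyelema-1,3,11(13)-trien-12,6α-olide, via Mannich base 15 (not isolated), via ammonium iodide 16 (not isolated), via silyl-protected methylene lactone 17 (not isolated)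
Conditions: LDA, THF, −78 °C; CH2=NMe2+ I−, −78 °C → rt; MeI, MeOH, rt; aq. NaHCO3, CH2Cl2; then 1 M HCl, THF, 0 °C
Reagents that add atoms: N,N-dimethylmethyleneiminium iodide (Eschenmoser's salt), C=[N+](C)C.[I-]
Why: Lactone-enolate Mannich reaction, quaternization and Hofmann-type elimination should install the exocyclic C11=C13 methylene (α-methylenation), and the acidic work-up should remove the TMS ether.

Step 12
Reactants: 19 (R)-2-(2,2-dimethyl-1,3-dioxolan-4-yl)ethan-1-ol
Product: 20 (R)-2-(2,2-dimethyl-1,3-dioxolan-4-yl)acetaldehyde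
Conditions: Dess–Martin periodinane, NaHCO3, CH2Cl2, 0 °C → rt
Reagents that add atoms: none
Why: Buffered Dess–Martin oxidation of the primary alcohol should give the aldehyde without disturbing the acetonide or its stereocentre.

Step 13
Reactants: 20 (R)-2-(2,2-dimethyl-1,3-dioxolan-4-yl)acetaldehyde
Product: 21 2-[(R)-2,2-dimethyl-1,3-dioxolan-4-yl]prop-2-enal
Conditions: CH2=NMe2+ I−, Et3N, CH2Cl2, rt
Reagents that add atoms: N,N-dimethylmethyleneiminium iodide (Eschenmoser's salt), C=[N+](C)C.[I-]
Why: Mannich reaction of the aldehyde followed by elimination of dimethylamine should give the 2-substituted acrolein (α-methylenation), in which the dioxolane stereocentre is no longer adjacent to an enolizable position.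

Step 14
Reactants: 21 2-[(R)-2,2-dimethyl-1,3-dioxolan-4-yl]prop-2-enal
Product: 22 2-[(R)-2,2-dimethyl-1,3-dioxolan-4-yl]prop-2-enoic acid
Conditions: NaClO2, NaH2PO4, 2-methyl-2-butene, t-BuOH/H2O, rt
Reagents that add atoms: sodium chlorite, [Na+].[O-]Cl=O
Why: Pinnick oxidation should convert the enal into the acrylic acid without touching the alkene or the acetonide.

Step 15
Reactants: 18 8β-hydroxyelema-1,3,11(13)-trien-12,6α-olide; 22 2-[(R)-2,2-dimethyl-1,3-dioxolan-4-yl]prop-2-enoic acid
Product: 23 8α-{2-[(R)-2,2-dimethyl-1,3-dioxolan-4-yl]acryloyloxy}elema-1,3,11(13)-trien-12,6α-olide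
Conditions: PPh3, DIAD (betaine pre-formed), THF/PhMe, 0 °C → rt
Reagents that add atoms: none
Why: Mitsunobu esterification should displace the activated axial 8β-oxyphosphonium group by the carboxylate with inversion (SN2), installing the side chain and the equatorial 8α configuration in one operation.

Step 16
Reactants: 23 8α-{2-[(R)-2,2-dimethyl-1,3-dioxolan-4-yl]acryloyloxy}elema-1,3,11(13)-trien-12,6α-olide
Product: 25 8α-{2-[(R)-2,2-dimethyl-1,3-dioxolan-4-yl]acryloyloxy}-15-oxoelema-1,3,11(13)-trien-12,6α-olide, via allylic alcohol 24 (not isolated)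
Conditions: SeO2, 1,4-dioxane, 70 °C
Reagents that add atoms: selenium dioxide, O=[Se]=O
Why: The selenium dioxide ene/[2,3]-sigmatropic sequence (Riley allylic oxidation) should attack the only electron-rich alkene that has allylic hydrogens, the isopropenyl group, at its methyl group and carry the alcohol on to the enal.

Step 17
Reactants: 25 8α-{2-[(R)-2,2-dimethyl-1,3-dioxolan-4-yl]acryloyloxy}-15-oxoelema-1,3,11(13)-trien-12,6α-olide
Product: 26 8α-[(3R)-3,4-dihydroxy-2-methylidenebutanoyloxy]-15-oxoelema-1,3,11(13)-trien-12,6α-olide (CNP0204284.1)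
Conditions: AcOH/H2O (4:1), 40 °C
Reagents that add atoms: none
Why: Mild aqueous acid should hydrolyse the isopropylidene acetal to the 3′,4′-diol (acetal hydrolysis) without affecting the esters, the enal or the α-methylene lactone.

Compound list
1 | (S)-4-(tert-butyldimethylsilyloxy)cyclopent-2-en-1-one | O=C1C=C[C@@H](O[Si](C)(C)C(C)(C)C)C1 | starting material
2 | (S)-4-(tert-butyldimethylsilyloxy)-2-iodocyclopent-2-en-1-one | O=C1C(I)=C[C@@H](O[Si](C)(C)C(C)(C)C)C1 | intermediate
3 | (S)-4-(tert-butyldimethylsilyloxy)-2-methylcyclopent-2-en-1-one | O=C1C(C)=C[C@@H](O[Si](C)(C)C(C)(C)C)C1 | intermediate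
4 | trans-4-(tert-butyldimethylsilyloxy)-2-methyl-3-(prop-1-en-2-yl)-1-(trimethylsilyloxy)cyclopent-1-ene | CC1=C(O[Si](C)(C)C)C[C@H](O[Si](C)(C)C(C)(C)C)[C@H]1C(C)=C | intermediate
5 | 3-(tert-butyldimethylsilyloxy)-5-methyl-4-(prop-1-en-2-yl)-1-(trimethylsilyloxy)bicyclo[3.1.0]hexane, CH2 anti to isopropenyl | C[C@@]12C[C@]1(O[Si](C)(C)C)C[C@H](O[Si](C)(C)C(C)(C)C)[C@H]2C(C)=C | intermediate
6 | 5-(tert-butyldimethylsilyloxy)-3-chloro-3-methyl-4-(prop-1-en-2-yl)cyclohexan-1-one (chloride epimers) | CC1(Cl)CC(=O)C[C@H](O[Si](C)(C)C(C)(C)C)[C@H]1C(C)=C | intermediate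
7 | (4,5-trans)-5-(tert-butyldimethylsilyloxy)-3-methyl-4-(prop-1-en-2-yl)cyclohex-2-en-1-one | CC1=CC(=O)C[C@H](O[Si](C)(C)C(C)(C)C)[C@H]1C(C)=C | intermediate
8 | methyl 2-[6-(tert-butyldimethylsilyloxy)-4-methyl-2-oxo-5-(prop-1-en-2-yl)cyclohex-3-en-1-yl]acetate (all-trans) | CC1=CC(=O)[C@@H](CC(=O)OC)[C@H](O[Si](C)(C)C(C)(C)C)[C@H]1C(C)=C | intermediate
9 | methyl 6α-(tert-butyldimethylsilyloxy)-8-(trimethylsilyloxy)-13-norelema-1,3,8-trien-12-oate | C=C[C@]1(C)C=C(O[Si](C)(C)C)[C@@H](CC(=O)OC)[C@H](O[Si](C)(C)C(C)(C)C)[C@H]1C(C)=C | intermediate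
10 | methyl 6α-(tert-butyldimethylsilyloxy)-8-oxo-13-norelema-1,3-dien-12-oate | C=C[C@]1(C)CC(=O)[C@@H](CC(=O)OC)[C@H](O[Si](C)(C)C(C)(C)C)[C@H]1C(C)=C | intermediate
11 | methyl 6α-hydroxy-8-oxo-13-norelema-1,3-dien-12-oate | C=C[C@]1(C)CC(=O)[C@@H](CC(=O)OC)[C@H](O)[C@H]1C(C)=C | intermediate
12 | 8-oxo-13-norelema-1,3-dien-12,6α-olide | C=C[C@]1(C)CC(=O)[C@H]2CC(=O)O[C@@H]2[C@H]1C(C)=C | intermediate
13 | 8β-hydroxy-13-norelema-1,3-dien-12,6α-olide | C=C[C@]1(C)C[C@@H](O)[C@H]2CC(=O)O[C@@H]2[C@H]1C(C)=C | intermediate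
14 | 8β-(trimethylsilyloxy)-13-norelema-1,3-dien-12,6α-olide | C=C[C@]1(C)C[C@@H](O[Si](C)(C)C)[C@H]2CC(=O)O[C@@H]2[C@H]1C(C)=C | intermediate
15 | 11-(dimethylaminomethyl)-8β-(trimethylsilyloxy)-13-norelema-1,3-dien-12,6α-olide (C11 epimers) | C=C[C@]1(C)C[C@@H](O[Si](C)(C)C)[C@H]2C(CN(C)C)C(=O)O[C@@H]2[C@H]1C(C)=C | intermediate
16 | trimethylammonium iodide of 15 | C=C[C@]1(C)C[C@@H](O[Si](C)(C)C)[C@H]2C(C[N+](C)(C)C)C(=O)O[C@@H]2[C@H]1C(C)=C.[I-] | intermediate
17 | 8β-(trimethylsilyloxy)elema-1,3,11(13)-trien-12,6α-olide | C=C[C@]1(C)C[C@@H](O[Si](C)(C)C)[C@H]2C(=C)C(=O)O[C@@H]2[C@H]1C(C)=C | intermediate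
18 | 8β-hydroxyelema-1,3,11(13)-trien-12,6α-olide | C=C[C@]1(C)C[C@@H](O)[C@H]2C(=C)C(=O)O[C@@H]2[C@H]1C(C)=C | intermediate
19 | (R)-2-(2,2-dimethyl-1,3-dioxolan-4-yl)ethan-1-ol | OCC[C@@H]1COC(C)(C)O1 | starting material
20 | (R)-2-(2,2-dimethyl-1,3-dioxolan-4-yl)acetaldehyde | O=CC[C@@H]1COC(C)(C)O1 | intermediate
21 | 2-[(R)-2,2-dimethyl-1,3-dioxolan-4-yl]prop-2-enal | O=CC(=C)[C@@H]1COC(C)(C)O1 | intermediate
22 | 2-[(R)-2,2-dimethyl-1,3-dioxolan-4-yl]prop-2-enoic acid | OC(=O)C(=C)[C@@H]1COC(C)(C)O1 | intermediate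
23 | 8α-{2-[(R)-2,2-dimethyl-1,3-dioxolan-4-yl]acryloyloxy}elema-1,3,11(13)-trien-12,6α-olide | C=C[C@]1(C)C[C@H](OC(=O)C(=C)[C@@H]3COC(C)(C)O3)[C@H]2C(=C)C(=O)O[C@@H]2[C@H]1C(C)=C | intermediate
24 | 15-hydroxy derivative of 23 | C=C[C@]1(C)C[C@H](OC(=O)C(=C)[C@@H]3COC(C)(C)O3)[C@H]2C(=C)C(=O)O[C@@H]2[C@H]1C(=C)CO | intermediate
25 | 15-oxo derivative of 23 | C=C[C@]1(C)C[C@H](OC(=O)C(=C)[C@@H]3COC(C)(C)O3)[C@H]2C(=C)C(=O)O[C@@H]2[C@H]1C(=C)C=O | intermediate
26 | 8α-[(3R)-3,4-dihydroxy-2-methylidenebutanoyloxy]-15-oxoelema-1,3,11(13)-trien-12,6α-olide (CNP0204284.1) | C=C[C@]1(C)C[C@H](OC(=O)C(=C)[C@@H](O)CO)[C@H]2C(=C)C(=O)O[C@@H]2[C@H]1C(=C)C=O | target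

Total step count: 17
Longest linear sequence: 14 steps (steps 1–11 and 15–17, from 1)

Steps most likely to fail

1. Step 5 (ring expansion). Iron(III) may also attack the isopropenyl group or strip the TBS ether, and competing cleavage of the external cyclopropane bond would give a ring-retained cyclopentanone instead of the cyclohexenone. The fallback sets out from 4 and comes back at 7, and still forms the six-membered ring by one-carbon expansion. Dibromocarbene (CHBr3, KOt-Bu, pentane, −20 °C) should add to the enol ether of 4 to give the 6,6-dibromo-1-silyloxybicyclo[3.1.0]hexane F1. On warming, F1 should undergo electrocyclic opening of the cyclopropane with loss of bromide and the silyl group to give the 2-bromo-3-methylcyclohexenone F2. Palladium-catalysed hydrostannolysis of the alkenyl bromide (Bu3SnH, Pd(PPh3)4) should then give 7.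

2. Step 15 (Mitsunobu inversion). E2 elimination of the activated axial alcohol may outrun SN2 displacement, and the phosphine may add to the α-methylene lactone. The fallback sets out from 12 and comes back at 23, and avoids substitution at C8.
   - The ketone of 12 is reduced under equilibrating Meerwein–Ponndorf–Verley conditions (Al(Oi-Pr)3, i-PrOH, PhMe, 60 °C). This should favour the equatorial alcohol 8α-hydroxy-13-norelema-1,3-dien-12,6α-olide F3, because its epimer suffers a 1,3-diaxial OH/CH3 contact.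
   - The chemistry of steps 10 and 11 is then repeated: silylation to the TMS ether F4, enolate Mannich reaction to the Mannich base F5, quaternization to the ammonium iodide F6, elimination to the silyl-protected methylene lactone F7, and acidic work-up to 8α-hydroxyelema-1,3,11(13)-trien-12,6α-olide F8.
   - Acylation with 22 under Yamaguchi conditions (2,4,6-trichlorobenzoyl chloride, Et3N, DMAP, PhMe), with retention at C8, gives 23.

3. Step 16 (allylic oxidation). Hydrogen abstraction may occur at the C5 methine instead of the methyl group, the enal may be over-oxidised, and the acidic selenium species may cleave the acetonide early. The fallback sets out from 23 and comes back at 25. A Schenck ene reaction with singlet oxygen (O2, tetraphenylporphyrin, hν, CH2Cl2, 0 °C) should convert the isopropenyl group into the primary allylic hydroperoxide F9. Kornblum–DeLaMare dehydration (Ac2O, pyridine) should then give enal 25.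

Further compounds
F1 | step 5 | 6,6-dibromo-3-(tert-butyldimethylsilyloxy)-5-methyl-4-(prop-1-en-2-yl)-1-(trimethylsilyloxy)bicyclo[3.1.0]hexane | C[C@@]12C(Br)(Br)[C@]1(O[Si](C)(C)C)C[C@H](O[Si](C)(C)C(C)(C)C)[C@H]2C(C)=C
F2 | step 5 | (4,5-trans)-2-bromo-5-(tert-butyldimethylsilyloxy)-3-methyl-4-(prop-1-en-2-yl)cyclohex-2-en-1-one | CC1=C(Br)C(=O)C[C@H](O[Si](C)(C)C(C)(C)C)[C@H]1C(C)=C
F3 | step 15 | 8α-hydroxy-13-norelema-1,3-dien-12,6α-olide | C=C[C@]1(C)C[C@H](O)[C@H]2CC(=O)O[C@@H]2[C@H]1C(C)=C
F4 | step 15 | 8α-(trimethylsilyloxy)-13-norelema-1,3-dien-12,6α-olide | C=C[C@]1(C)C[C@H](O[Si](C)(C)C)[C@H]2CC(=O)O[C@@H]2[C@H]1C(C)=C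
F5 | step 15 | 11-(dimethylaminomethyl)-8α-(trimethylsilyloxy)-13-norelema-1,3-dien-12,6α-olide (C11 epimers) | C=C[C@]1(C)C[C@H](O[Si](C)(C)C)[C@H]2C(CN(C)C)C(=O)O[C@@H]2[C@H]1C(C)=C
F6 | step 15 | trimethylammonium iodide of F5 | C=C[C@]1(C)C[C@H](O[Si](C)(C)C)[C@H]2C(C[N+](C)(C)C)C(=O)O[C@@H]2[C@H]1C(C)=C.[I-]
F7 | step 15 | 8α-(trimethylsilyloxy)elema-1,3,11(13)-trien-12,6α-olide | C=C[C@]1(C)C[C@H](O[Si](C)(C)C)[C@H]2C(=C)C(=O)O[C@@H]2[C@H]1C(C)=C
F8 | step 15 | 8α-hydroxyelema-1,3,11(13)-trien-12,6α-olide | C=C[C@]1(C)C[C@H](O)[C@H]2C(=C)C(=O)O[C@@H]2[C@H]1C(C)=C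
F9 | step 16 | 15-hydroperoxy derivative of 23 | C=C[C@]1(C)C[C@H](OC(=O)C(=C)[C@@H]3COC(C)(C)O3)[C@H]2C(=C)C(=O)O[C@@H]2[C@H]1C(=C)COO
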